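The plan unravels the oxolane hemiketal (O–C1–C2–C3–C4) into an isomeric six-membered pyranose in which C1 is tied to an oxygen on C5. That oxygen sits β to H6, the acidic γ-proton of the butenolide ring (C6–C7–C11–C12–O). In one operation base expels it. The C5=C6 double bond forms with ring-enforced geometry, the C1 ketone is released, and the tertiary C4 hydroxyl recaptures it. The 11-oxabicyclo[5.3.1] skeleton thereby contracts to the 11-oxabicyclo[6.2.1] core. The precursor, a bridged 4-methylpyranose, comes from Achmatowicz oxidation of a [6](2,5)furanophane assembled by a vinylogous aldol reaction and a Nozaki–Hiyama–Kishi macrocyclisation.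

Key step: step 20

Remark (numbering): germacrane numbering of the target is used throughout. C1 is the hemiketal carbon, C2/C3 the CH2CH2 unit, C4 the C(CH3)–O carbon, C5 the =CH, C6 the enol-lactone carbon, C7=C11 the butenolide alkene, C8 the acyloxy carbon, C9 the CH2, C10 the CH(CH3), C12 the lactone C=O, C13 the CH2O, and C14/C15 the methyls on C10/C4. O5 is the oxygen on C5 and C2' is the carbinol carbon of the side chain.

Remark (assumption): C6 of 18–28 is drawn as one epimer, but either serves because C5 and C6 become sp2 in step 20. For the catalysts of steps 2, 11 and 14, the enantiomer that gives the drawn configuration is used.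

Step 1
Reactants: 1 2-acetylfuran; 2 triethyl phosphonoacetate
Product: 3 ethyl (E)-3-(furan-2-yl)but-2-enoate
Conditions: NaH, THF, 0 °C to reflux; Z isomer removed by chromatography
Reagents that add atoms: none
Why: Horner–Wadsworth–Emmons olefination of an aryl methyl ketone should favour the E-enoate, and a single geometry is needed for the asymmetric reduction.

Step 2
Reactants: 3 ethyl (E)-3-(furan-2-yl)but-2-enoate
Product: 4 ethyl (R)-3-(furan-2-yl)butanoate
Conditions: Cu(OAc)2·H2O (2 mol %), DTBM-SEGPHOS (2 mol %), (EtO)2MeSiH, t-BuOH, toluene, 0 °C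
Reagents that add atoms: none
Why: Copper-hydride-catalysed asymmetric conjugate reduction of a β-aryl-β-methyl enoate sets C10, the ligand enantiomer being chosen so that hydride reaches the face giving (R).

Step 3
Reactants: 4 ethyl (R)-3-(furan-2-yl)butanoate
Product: 5 (R)-3-(furan-2-yl)butan-1-ol
Conditions: LiAlH4, Et2O, 0 °C
Reagents that add atoms: none
Why: Hydride reduction of the ester gives the C8 primary alcohol without touching C10 or the furan.

Step 4
Reactants: 5 (R)-3-(furan-2-yl)butan-1-ol
Product: 7 5-[(2R)-4-hydroxybutan-2-yl]furan-2-carbaldehyde, via dilithio species 6 (not isolated)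
Conditions: n-BuLi (2.2 equiv), TMEDA, THF, −78 to 0 °C; DMF, −78 °C to rt; H2O
Reagents that add atoms: N,N-dimethylformamide CN(C)C=O
Why: After alkoxide formation the free α-position of the 2-alkylfuran is lithiated, and formylation with DMF installs C5 (directed furan α-lithiation/formylation).

Step 5
Reactants: 8 but-2-yne-1,4-diol
Product: 9 4-(tert-butyldiphenylsilyloxy)but-2-yn-1-ol
Conditions: 8 (4 equiv), TBDPSCl, imidazole, DMF, 0 °C to rt
Reagents that add atoms: tert-butyl(chloro)diphenylsilane CC(C)(C)[Si](Cl)(c1ccccc1)c1ccccc1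
Why: Statistical monosilylation with excess diol protects the future C13 oxygen as a bulky, acid-stable silyl ether.

Step 6
Reactants: 9 4-(tert-butyldiphenylsilyloxy)but-2-yn-1-ol
Product: 10 4-(tert-butyldiphenylsilyloxy)but-2-yn-1-yl methyl carbonate
Conditions: ClCO2Me, pyridine, CH2Cl2, 0 °C
Reagents that add atoms: methyl chloroformate COC(=O)Cl
Why: Acylation of the primary propargylic alcohol gives the carbonate needed for ionisation by Pd(0).

Step 7
Reactants: 10 4-(tert-butyldiphenylsilyloxy)but-2-yn-1-yl methyl carbonate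
Product: 11 methyl 2-[(tert-butyldiphenylsilyloxy)methyl]buta-2,3-dienoate
Conditions: Pd(OAc)2 (3 mol %), PPh3 (12 mol %), CO (5 bar), MeOH, 45 °C
Reagents that add atoms: carbon monoxide [C-]#[O+]
Why: Pd(0)-catalysed decarboxylative carbonylation of a propargylic carbonate proceeds through an allenylpalladium methoxide and delivers the 2,3-dienoate, introducing C12.

Step 8
Reactants: 11 methyl 2-[(tert-butyldiphenylsilyloxy)methyl]buta-2,3-dienoate
Product: 12 4-iodo-3-[(tert-butyldiphenylsilyloxy)methyl]furan-2(5H)-one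
Conditions: I2 (2 equiv), MeCN–H2O 15:1, rt to 60 °C
Reagents that add atoms: iodine II
Why: In the iodolactonisation of the 2,3-allenoate, iodine goes to the central carbon C7 and the ester oxygen closes onto C6, so ring formation fixes the cis relation of C6 and C12 across the tetrasubstituted C7=C11 bond.

Step 9
Reactants: 13 (S)-3-bromo-2-hydroxy-2-methylpropanoic acid
Product: 15 (S)-3-chloro-2-hydroxy-2-methylpropanoic acid, via sodium glycidate 14 (not isolated)
Conditions: NaOH (2.1 equiv), H2O, 0 °C to rt; then conc. HCl, 0 °C to rt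
Reagents that add atoms: hydrogen chloride Cl
Why: Halohydrin-to-epoxide closure followed by chloride opening at the unhindered CH2 (the carboxyl group disfavours attack at the tertiary carbon) exchanges Br for Cl without breaking any bond at C2'.

Step 10
Reactants: 15 (S)-3-chloro-2-hydroxy-2-methylpropanoic acid
Product: 17 (S)-3-chloro-2-methyl-2-(triethylsilyloxy)propanoic acid, via bis-silyl derivative 16 (not isolated)
Conditions: TESOTf (2.3 equiv), 2,6-lutidine, CH2Cl2, 0 °C; then THF–H2O, cat. AcOH, rt
Reagents that add atoms: triethylsilyl trifluoromethanesulfonate CC[Si](CC)(CC)OS(=O)(=O)C(F)(F)F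
Why: Exhaustive silylation followed by selective hydrolysis of the labile silyl ester masks the tertiary hydroxyl, so the acid cannot self-acylate in step 15.

Step 11
Reactants: 7 5-[(2R)-4-hydroxybutan-2-yl]furan-2-carbaldehyde; 12 4-iodo-3-[(tert-butyldiphenylsilyloxy)methyl]furan-2(5H)-one
Product: 18 (5R,6S,10R) vinylogous aldol adduct
Conditions: axially chiral guanidine base (5 mol %), THF, −40 °C
Reagents that add atoms: none
Why: The direct catalytic asymmetric vinylogous aldol reaction of a halogenated furanone joins C6 to the non-enolisable furfural carbon C5, the catalyst setting (5R), which later relays to C4.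

Step 12
Reactants: 18 (5R,6S,10R) vinylogous aldol adduct
Product: 19 seco hydroxy aldehyde (C8 aldehyde)
Conditions: TEMPO (10 mol %), PhI(OAc)2 (1.1 equiv), CH2Cl2, 0 °C to rt
Reagents that add atoms: none
Why: Oxoammonium (TEMPO) oxidation is sterically selective for the primary C8 alcohol over the hindered secondary C5 carbinol, and it is non-basic, so the aldol unit survives.

Step 13
Reactants: 19 seco hydroxy aldehyde (C8 aldehyde)
Product: 20 C5 triethylsilyl ether of the seco iodo aldehyde
Conditions: TESCl, imidazole, CH2Cl2, 0 °C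
Reagents that add atoms: chlorotriethylsilane CC[Si](Cl)(CC)CC
Why: Silylation under weakly basic conditions masks C5–OH, so the only free hydroxyl after ring closure is the one on C8.

Step 14
Reactants: 20 C5 triethylsilyl ether of the seco iodo aldehyde
Product: 21 (5R,6R,8S,10R) furanophane alcohol
Conditions: CrCl2 (10 equiv), NiCl2 (2 mol %), chiral oxazoline–sulfonamide ligand (11 equiv), Et3N, THF, rt, slow addition of 20 (final 2 mM)
Reagents that add atoms: none
Why: In this Nozaki–Hiyama–Kishi macrocyclisation, Ni inserts into C7–I and the alkenylchromium adds chemoselectively to the C8 aldehyde to close the ten-membered carbocycle as a 2,5-bridged furan, the ligand on chromium being chosen to expose the aldehyde face that gives (8S).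

Step 15
Reactants: 21 (5R,6R,8S,10R) furanophane alcohol; 17 (S)-3-chloro-2-methyl-2-(triethylsilyloxy)propanoic acid
Product: 23 furanophane C8 ester, via mixed anhydride 22 (not isolated)
Conditions: 17, 2,4,6-trichlorobenzoyl chloride, Et3N, toluene, rt; then 21, DMAP, 0 °C to rt
Reagents that add atoms: none
Why: Yamaguchi esterification acylates the only free hydroxyl with retention at C8 and C2', and Et3N/DMAP are too weak to trigger β-elimination of the C5 silyloxy group.

Step 16
Reactants: 23 furanophane C8 ester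
Product: 25 1,5-oxygen-bridged pyranone hemiketal, via Z-enedione 24 (not isolated)
Conditions: NBS (1.05 equiv), THF–H2O 4:1, 0 °C; then TsOH·H2O (cat.), rt
Reagents that add atoms: water O
Why: In this Achmatowicz rearrangement, oxidative opening of the 2,5-dialkylfuran gives the Z-enedione, acid removes the C5 TES ether, and O5 adds to the C1 ketone to give the 6-hydroxypyran-3-one, with C5 retained and C1 forced cis by the C6–C10 bridge.

Step 17
Reactants: 25 1,5-oxygen-bridged pyranone hemiketal
Product: 26 C1 triethylsilyl ketal of the bridged enone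
Conditions: TESOTf, 2,6-lutidine, CH2Cl2, −78 to −20 °C
Reagents that add atoms: triethylsilyl trifluoromethanesulfonate CC[Si](CC)(CC)OS(=O)(=O)C(F)(F)F
Why: Silylation of the exo hemiketal hydroxyl stops ring–chain tautomerism, so C1 cannot appear as a ketone in step 19, and it re-silylates any side-chain hydroxyl bared in step 16.

Step 18
Reactants: 26 C1 triethylsilyl ketal of the bridged enone
Product: 27 bridged tetrahydropyran-3-one (C4 ketone)
Conditions: H2 (1 bar), 5% Pd/C, EtOAc, rt
Reagents that add atoms: none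
Why: Catalytic hydrogenation saturates the cis-disubstituted C2=C3 enone bond, whereas the tetrasubstituted, electron-poor C7=C11 bond and the alkyl chloride should be inert.

Step 19
Reactants: 27 bridged tetrahydropyran-3-one (C4 ketone)
Product: 28 (4R) bridged 4-methylpyranose (tertiary C4 carbinol)
Conditions: MeMgBr, anhydrous CeCl3, THF, −78 °C; AcOH quench at −78 °C
Reagents that add atoms: methylmagnesium bromide C[Mg]Br
Why: The weakly basic organocerium reagent adds 1,2 to the ketone in preference to the lactone and the hindered ester, attacking the face opposite the C6–C10 bridge so that CH3 lands anti to C6, which with (5R) gives (4R).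

Step 20
Reactants: 28 (4R) bridged 4-methylpyranose (tertiary C4 carbinol)
Product: 30 1,4-oxygen-bridged hemiketal dienolide (bis-silyl ether of the core), via ring-opened hydroxy ketone 29 (not isolated)
Conditions: DBU (1.5 equiv), CH2Cl2, 0 °C to rt; pH 7 buffer
Reagents that add atoms: none
Why: DBU removes H6, the γ-proton of the butenolide, and the resulting 2-oxidofuran expels the pyranose oxygen from C5 (E1cB), which creates C5=C6 and leaves a C1 silyl-hemiketal alkoxide that collapses to the C1 ketone 29 with loss of triethylsilanolate. The free tertiary C4–OH then adds transannularly to C1=O (5-exo-trig), so the six-membered ring O–C5–C4–C3–C2–C1 is replaced by the five-membered ring O–C4–C3–C2–C1 and the [5.3.1] bicycle becomes the [6.2.1] core. The closest known reaction types are the DBU-induced β-elimination of γ-(1-silyloxyalkyl)butenolides to γ-alkylidenebutenolides and the pyranose-to-furanose isomerisation of hemiketals. The alkene geometry follows from the bicycle, in which the bridgehead H5 points outwards and anti to C7, so C4 ends up cis to C7 as O5 departs perpendicular to the oxidofuran plane. The new stereocentre C1 is controlled by C4, because a six-atom bridge can span the oxolane only cis and the hemiketal forms reversibly, so it should settle as (1S), while C4, C8, C10 and C2' are not touched. The step needs expulsion of O5 rather than of the C13 silyloxy group from the same dienolate, which is secured by the better hemiketal-type leaving group, the strain released and the fully conjugated dienolide formed, and short exposure to base limits epimerisation at C10 through 29.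

Step 21
Reactants: 30 1,4-oxygen-bridged hemiketal dienolide (bis-silyl ether of the core)
Product: 31 13-hydroxy compound (13-O-deacetyl target)
Conditions: HF·pyridine, pyridine, THF, 0 °C to rt
Reagents that add atoms: none
Why: Buffered fluoride desilylation removes the primary TBDPS and the tertiary TES ether without the basicity that would close the chlorohydrin to an epoxide.

Step 22
Reactants: 31 13-hydroxy compound (13-O-deacetyl target)
Product: 32 CNP0414417.1
Conditions: Ac2O (1.2 equiv), pyridine, CH2Cl2, 0 °C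
Reagents that add atoms: acetic anhydride CC(=O)OC(C)=O
Why: Acetylation without DMAP is selective for the primary allylic C13–OH, since the tertiary hemiketal and side-chain hydroxyls are too hindered to react.

Compound list
1 | 2-acetylfuran | CC(=O)c1ccco1 | starting material
2 | triethyl phosphonoacetate | CCOC(=O)CP(=O)(OCC)OCC | starting material
3 | ethyl (E)-3-(furan-2-yl)but-2-enoate | C/C(=C\C(=O)OCC)c1ccco1 | intermediate
4 | ethyl (R)-3-(furan-2-yl)butanoate | C[C@H](CC(=O)OCC)c1ccco1 | intermediate
5 | (R)-3-(furan-2-yl)butan-1-ol | C[C@H](CCO)c1ccco1 | intermediate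
6 | O,C-dilithio derivative of 5 (lithium alkoxide, 5-lithiofuran) | C[C@H](CCO[Li])c1ccc([Li])o1 | intermediate
7 | 5-[(2R)-4-hydroxybutan-2-yl]furan-2-carbaldehyde | C[C@H](CCO)c1ccc(C=O)o1 | intermediate
8 | but-2-yne-1,4-diol | OCC#CCO | starting material
9 | 4-(tert-butyldiphenylsilyloxy)but-2-yn-1-ol | OCC#CCO[Si](c1ccccc1)(c1ccccc1)C(C)(C)C | intermediate
10 | 4-(tert-butyldiphenylsilyloxy)but-2-yn-1-yl methyl carbonate | COC(=O)OCC#CCO[Si](c1ccccc1)(c1ccccc1)C(C)(C)C | intermediate
11 | methyl 2-[(tert-butyldiphenylsilyloxy)methyl]buta-2,3-dienoate | C=C=C(CO[Si](c1ccccc1)(c1ccccc1)C(C)(C)C)C(=O)OC | intermediate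
12 | 4-iodo-3-[(tert-butyldiphenylsilyloxy)methyl]furan-2(5H)-one | O=C1OCC(I)=C1CO[Si](c1ccccc1)(c1ccccc1)C(C)(C)C | intermediate
13 | (S)-3-bromo-2-hydroxy-2-methylpropanoic acid | OC(=O)[C@](C)(O)CBr | starting material
14 | sodium (R)-2-methyloxirane-2-carboxylate | [Na+].[O-]C(=O)[C@@]1(C)CO1 | intermediate
15 | (S)-3-chloro-2-hydroxy-2-methylpropanoic acid | OC(=O)[C@](C)(O)CCl | intermediate
16 | triethylsilyl (S)-3-chloro-2-methyl-2-(triethylsilyloxy)propanoate | CC[Si](CC)(CC)OC(=O)[C@](C)(O[Si](CC)(CC)CC)CCl | intermediate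
17 | (S)-3-chloro-2-methyl-2-(triethylsilyloxy)propanoic acid | OC(=O)[C@](C)(O[Si](CC)(CC)CC)CCl | intermediate
18 | aldol adduct (5R,6S,10R): furan C1–C4 bearing C10H(CH3)CH2CH2OH on C1 and C5H(OH) on C4, with C5 bonded to C6 of the 4-iodo-3-(TBDPSOCH2)butenolide | C[C@H](CCO)c1ccc(o1)[C@H](O)[C@@H]1OC(=O)C(CO[Si](c2ccccc2)(c2ccccc2)C(C)(C)C)=C1I | intermediate
19 | seco hydroxy aldehyde (18 with C8 as CHO) | C[C@H](CC=O)c1ccc(o1)[C@H](O)[C@@H]1OC(=O)C(CO[Si](c2ccccc2)(c2ccccc2)C(C)(C)C)=C1I | intermediate
20 | C5-O-triethylsilyl ether of 19 | C[C@H](CC=O)c1ccc(o1)[C@H](O[Si](CC)(CC)CC)[C@@H]1OC(=O)C(CO[Si](c2ccccc2)(c2ccccc2)C(C)(C)C)=C1I | intermediate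
21 | [6](2,5)furanophane alcohol (5R,6R,8S,10R): furan C1–C4 bridged by C5(OTES)–C6–C7–C8(OH)–C9–C10(CH3), butenolide fused at C6–C7 | C[C@@H]1C[C@H](O)C2=C(CO[Si](c3ccccc3)(c3ccccc3)C(C)(C)C)C(=O)O[C@H]2[C@@H](O[Si](CC)(CC)CC)c2ccc1o2 | intermediate
22 | mixed anhydride of 17 with 2,4,6-trichlorobenzoic acid | O=C(OC(=O)[C@](C)(O[Si](CC)(CC)CC)CCl)c1c(Cl)cc(Cl)cc1Cl | intermediate
23 | furanophane C8 ester (21 acylated at O8 by 17) | C[C@@H]1C[C@H](OC(=O)[C@](C)(O[Si](CC)(CC)CC)CCl)C2=C(CO[Si](c3ccccc3)(c3ccccc3)C(C)(C)C)C(=O)O[C@H]2[C@@H](O[Si](CC)(CC)CC)c2ccc1o2 | intermediate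
24 | macrocyclic (2Z)-ene-1,4-dione, C5–OTES | C[C@@H]1C[C@H](OC(=O)[C@](C)(O[Si](CC)(CC)CC)CCl)C2=C(CO[Si](c3ccccc3)(c3ccccc3)C(C)(C)C)C(=O)O[C@H]2[C@@H](O[Si](CC)(CC)CC)C(=O)/C=C\C1=O | intermediate
25 | bridged pyranone hemiketal: O5 links C5 and C1, C4 ketone, C2=C3, C1–OH anti to the C6–C10 bridge | C[C@@H]1C[C@H](OC(=O)[C@](C)(O[Si](CC)(CC)CC)CCl)C2=C(CO[Si](c3ccccc3)(c3ccccc3)C(C)(C)C)C(=O)O[C@H]2[C@H]3O[C@]1(O)C=CC3=O | intermediate
26 | C1-O-triethylsilyl ketal of 25 | C[C@@H]1C[C@H](OC(=O)[C@](C)(O[Si](CC)(CC)CC)CCl)C2=C(CO[Si](c3ccccc3)(c3ccccc3)C(C)(C)C)C(=O)O[C@H]2[C@H]3O[C@]1(O[Si](CC)(CC)CC)C=CC3=O | intermediate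
27 | 2,3-dihydro derivative of 26 (bridged tetrahydropyran-3-one) | C[C@@H]1C[C@H](OC(=O)[C@](C)(O[Si](CC)(CC)CC)CCl)C2=C(CO[Si](c3ccccc3)(c3ccccc3)C(C)(C)C)C(=O)O[C@H]2[C@H]3O[C@]1(O[Si](CC)(CC)CC)CCC3=O | intermediate
28 | (4R)-tertiary carbinol: 27 with C4(OH)(CH3), CH3 anti to C6 | C[C@@H]1C[C@H](OC(=O)[C@](C)(O[Si](CC)(CC)CC)CCl)C2=C(CO[Si](c3ccccc3)(c3ccccc3)C(C)(C)C)C(=O)O[C@H]2[C@H]3O[C@]1(O[Si](CC)(CC)CC)CC[C@@]3(C)O | intermediate
29 | ring-opened 4-hydroxy-1-ketone (ten-membered carbocycle, C5=C6 alkylidene butenolide) | CC(C)(C)[Si](c1ccccc1)(c1ccccc1)OCC1=C2/C(=C\[C@](C)(O)CCC(=O)[C@H](C)C[C@@H]2OC(=O)[C@](C)(O[Si](CC)(CC)CC)CCl)OC1=O | intermediate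
30 | (1S,4R,8S,10R) 1,4-epoxy-1-hydroxy dienolide, 13-OTBDPS, side-chain OTES | CC(C)(C)[Si](c1ccccc1)(c1ccccc1)OCC1=C2/C(=C\[C@@]3(C)CC[C@](O)(O3)[C@H](C)C[C@@H]2OC(=O)[C@](C)(O[Si](CC)(CC)CC)CCl)OC1=O | intermediate
31 | 13-hydroxy compound (13-O-deacetyl target) | OCC1=C2/C(=C\[C@@]3(C)CC[C@](O)(O3)[C@H](C)C[C@@H]2OC(=O)[C@](C)(O)CCl)OC1=O | intermediate
32 | CNP0414417.1 | CC(=O)OCC1=C2/C(=C\[C@@]3(C)CC[C@](O)(O3)[C@H](C)C[C@@H]2OC(=O)[C@](C)(O)CCl)OC1=O | target

Total step count: 22. Longest linear sequence: 16 (steps 1–4 and 11–22).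

Steps most likely to fail

Step 14 (macrocyclisation).
- **What may go wrong:** The C7–metal species may undergo reductive β-elimination of the lactone carboxylate, opening to an allenoate. Oligomerisation may outrun ring closure, or the facial selectivity at C8 may be poor.
- **Fallback:** It sets out from 4 and 12 and returns at 23, forming C7–C8 first and closing the ring at C5–C6.
  - Ester 4 is converted (MeNHOMe·HCl, i-PrMgCl) into the Weinreb amide F1.
  - Butenolide 12 is aromatised (TIPSOTf, Et3N) to the 4-iodo-2-silyloxyfuran F2. Its I/Mg exchange (i-PrMgCl·LiCl) gives a furyl Grignard reagent that cannot β-eliminate.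
  - Acylation by F1 and acidic work-up give the 4-acylbutenolide F3.
  - CBS reduction with (R)-Me-CBS/BH3 sets C8 in the (8S)-alcohol F4.
  - Yamaguchi esterification with 17 gives the ester F5, and Vilsmeier–Haack formylation of the free furan position gives the seco aldehyde F6.
  - An intramolecular vinylogous Mukaiyama aldol reaction (TESOTf, i-Pr2NEt, high dilution) then closes the ring to 23. The C5 epimers are separated at that point.

Step 19 (methyl addition).
- **What may go wrong:** The methyl nucleophile may deprotonate C6 or C5 and cause premature elimination. It may attack the lactone or ester carbonyls, or the facial bias may be insufficient.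
- **Fallback:** It sets out from 27 and returns at 28, replacing the basic nucleophile by electrophilic, non-basic chemistry.
  - Lombardo methylenation (Zn, CH2Br2, TiCl4) gives the 4-methylene compound F7.
  - NIS in wet THF forms the iodonium ion on the open face, and water opens it at the tertiary C4 from the bridge side. This gives the iodohydrin F8, with oxygen and carbon placed as in 28.
  - Radical deiodination (Bu3SnH, AIBN) converts CH2I into C15H3. The primary chloride should react far more slowly.

Step 20 (key step).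
- **What may go wrong:** The same dienolate may lose the C13 silyloxy group instead. C10 may epimerise through the transient ketone, or O5 may fail to leave.
- **Fallback:** It sets out from 28 and returns at 30, separating ring contraction from elimination.
  - AcOH–THF–H2O removes the C1 silyl group, and the hemiketal equilibrates through the hydroxy ketone to the oxolane hemiketal with free C5–OH, F9.
  - Only this isomer carries a secondary hydroxyl, so MsCl/Et3N drains the equilibrium into the C5 mesylate F10.
  - Brief treatment with DBU eliminates the much better leaving group to give 30.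

Further compounds
F1 | step 14 | (R)-3-(furan-2-yl)-N-methoxy-N-methylbutanamide | C[C@H](CC(=O)N(C)OC)c1ccco1
F2 | step 14 | 4-iodo-3-[(tert-butyldiphenylsilyloxy)methyl]-2-(triisopropylsilyloxy)furan | CC(C)[Si](Oc1occ(I)c1CO[Si](c1ccccc1)(c1ccccc1)C(C)(C)C)(C(C)C)C(C)C
F3 | step 14 | 4-[(R)-3-(furan-2-yl)butanoyl]-3-[(tert-butyldiphenylsilyloxy)methyl]furan-2(5H)-one | C[C@H](CC(=O)C1=C(CO[Si](c2ccccc2)(c2ccccc2)C(C)(C)C)C(=O)OC1)c1ccco1
F4 | step 14 | (8S,10R)-alcohol from F3 | C[C@H](C[C@H](O)C1=C(CO[Si](c2ccccc2)(c2ccccc2)C(C)(C)C)C(=O)OC1)c1ccco1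
F5 | step 14 | C8 ester of F4 with 17 | C[C@H](C[C@H](OC(=O)[C@](C)(O[Si](CC)(CC)CC)CCl)C1=C(CO[Si](c2ccccc2)(c2ccccc2)C(C)(C)C)C(=O)OC1)c1ccco1
F6 | step 14 | 5-formylfuran derivative of F5 (seco aldehyde) | C[C@H](C[C@H](OC(=O)[C@](C)(O[Si](CC)(CC)CC)CCl)C1=C(CO[Si](c2ccccc2)(c2ccccc2)C(C)(C)C)C(=O)OC1)c1ccc(C=O)o1
F7 | step 19 | 4-methylene analogue of 27 | C[C@@H]1C[C@H](OC(=O)[C@](C)(O[Si](CC)(CC)CC)CCl)C2=C(CO[Si](c3ccccc3)(c3ccccc3)C(C)(C)C)C(=O)O[C@H]2[C@H]3O[C@]1(O[Si](CC)(CC)CC)CCC3=C
F8 | step 19 | 4-hydroxy-4-(iodomethyl) analogue of 28 | C[C@@H]1C[C@H](OC(=O)[C@](C)(O[Si](CC)(CC)CC)CCl)C2=C(CO[Si](c3ccccc3)(c3ccccc3)C(C)(C)C)C(=O)O[C@H]2[C@H]3O[C@]1(O[Si](CC)(CC)CC)CC[C@@]3(CI)O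
F9 | step 20 | 1,4-epoxy-1-hydroxy isomer with free (5R)-OH and C6–H | C[C@@H]1C[C@H](OC(=O)[C@](C)(O[Si](CC)(CC)CC)CCl)C2=C(CO[Si](c3ccccc3)(c3ccccc3)C(C)(C)C)C(=O)O[C@H]2[C@@H](O)[C@@]2(C)CC[C@]1(O)O2
F10 | step 20 | C5 methanesulfonate of F9 | C[C@@H]1C[C@H](OC(=O)[C@](C)(O[Si](CC)(CC)CC)CCl)C2=C(CO[Si](c3ccccc3)(c3ccccc3)C(C)(C)C)C(=O)O[C@H]2[C@@H](OS(C)(=O)=O)[C@@]2(C)CC[C@]1(O)O2
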